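Read each substrate peak as the logarithm ln(c(substrate) at start / c(substrate)), and watch where it stops.

all flasks: substrate 0.10 M
- epsilon: partner 0.13 M; scavenger 0.10 M; free catalyst 2 mM; the very flask that is asked about, followed so far
- alpha: partner 0.26 M; scavenger 0.10 M; free catalyst 2 mM; run made earlier
- flask: partner 0.130 M; scavenger 0.100 M; free catalyst 2.0 mM; time 10 d

| run | time / d | substrate / % | target / % |
|---|---|---|---|
| epsilon | 0.833 | 74.8 | 23.6 |
| epsilon | 1.67 | 64.4 | 33.3 |
| epsilon | 2.50 | 57.8 | 39.8 |
| epsilon | 3.00 | 57.4 | 38.9 |
| alpha | 0.833 | 59.6 | 39.5 |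
| alpha | 1.67 | 43.3 | 57.6 |
| alpha | 4.00 | 27.0 | 70.5 |
| alpha | 10.0 | 25.7 | 74.6 |

(each reading ± 1 percentage point)

* part of the substrate that has reacted at 10 d
* share of the unused partner that is free and not bound as idle adduct, at 10 d

1. I treated substrate loss as pseudo-first-order with a rate constant a·exp(−λt) that dies away at λ. Integrated, the logarithm equals (a/λ)(1 − exp(−λt)), so it stops at a/λ, the reach. Epsilon's last two readings gave a reach of 0.552.

2. Time: alpha's substrate moved 1.3 percentage points from 4.00 d to 10.0 d, against a scatter of 1 point, and epsilon read 57.8 % and then 57.4 %. So I expected nothing from running on to 10 d.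

3. Partner: I took a as proportional to c(partner) and defined the reach per unit of c(partner) charged, 4.24 M⁻¹, as ρ. Alpha holds twice epsilon's partner, so ρ should have matched there. It read 5.13 M⁻¹, more than epsilon's, so ρ is a local reading. I kept epsilon's value, as epsilon is this recipe.

4. Catalyst and scavenger: both runs held 2 mM and 0.10 M, so the readings show neither effect.

5. For this flask, ρ·c(partner) gave 42.4 % reacted.

The forecast was higher, at 46.5 % (43 % to 51 %), with 97 % (75 % to 100 %) for the free share, and it read the stall as “the catalyst dying, probably through the scavenger”.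

The flask gave 43.0 % reacted, at the low end of the forecast's range, and >99.9 % free, inside its range; my 42.4 % lay 0.60 points below the first.

    catalyst intermediate A ⇌ catalyst intermediate B (K = 0.340, k = 16.0 h⁻¹)
    substrate + free catalyst → catalyst intermediate A (k = 590 M⁻¹ h⁻¹)
    catalyst intermediate E → free catalyst + target (k = 100 h⁻¹)
    partner + catalyst intermediate B ⇌ catalyst intermediate C (K = 1.30 M⁻¹, k = 13000 M⁻¹ h⁻¹)
    catalyst intermediate D → catalyst intermediate E (k = 3.50 h⁻¹)
    partner + released group ⇌ idle adduct, settled at all times (K = 30.0 M⁻¹)
    partner → decomposed reagent (k = 0.0330 h⁻¹)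
    scavenger + released group → scavenged by-product (k = 58.0 M⁻¹ h⁻¹)
    catalyst intermediate C ⇌ released group + catalyst intermediate D (K = 0.140 M, k = 29.0 h⁻¹)

In this flask, partner's half-life by decomposition, 0.875 d, was shorter than substrate's 2.3 d by its step with free catalyst at 0.594 d. At 10.0 d the flask held 0 % of its partner, the first to run out, and 0.0890 M of decomposed reagent against 0.0410 M of target, while the catalyst charged stood as 74.6 % catalyst intermediate A and 25.4 % catalyst intermediate B.

For a neighbour flask with 0.078 M partner, ρ gives 28.2 % reacted; that flask gave 28.0 %.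

Readings and results are simulated for substances that don't exist; scatter was added.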